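**Strategy.** The dimer is cut at the interflavan bond C4(upper)–C6(lower) into a C4 cation of an epioritin unit and an ent-oritin-4α-ol nucleophile made from daphnetin. Everything rests on opening ring C of the upper unit at C2–C3: C2, which carries O1 and ring B, is an ester carbonyl carbon in disguise, and C3–C4 is an allyl group ortho to O1 on ring A. One Tebbe-mediated methylenation/olefin-metathesis cascade turns the 2-allylaryl 4-(benzyloxy)benzoate 7 into the cyclic enol ether (flav-2-ene) 9, closing ring C through C2=C3. Hydroboration, oxidation and a dynamic kinetic transfer hydrogenation then set C2 and C3.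

Key step: step 5

Assumption: the sense of induction of the chiral catalysts in steps 8 and 12 is assigned by analogy; the antipodal catalyst would be used if a pilot run showed the opposite sense.

**Route**

Step 1
Reactants: 1 pyrogallol
Product: 2 2,2-diphenyl-1,3-benzodioxol-4-ol
Conditions: Ph2CCl2 (1.1 equiv), neat, 160–170 °C
Reagents that add atoms: dichlorodiphenylmethane ClC(Cl)(c1ccccc1)c1ccccc1
Why: Double substitution of the gem-dichloride by two adjacent hydroxyls (ketal formation) masks the future 7,8-diol as a hydrogenolysable ketal and leaves the third hydroxyl, the future O1, free.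

Step 2
Reactants: 2 2,2-diphenyl-1,3-benzodioxol-4-ol; 3 allyl bromide
Product: 4 4-(allyloxy)-2,2-diphenyl-1,3-benzodioxole
Conditions: K2CO3, acetone, reflux
Reagents that add atoms: none
Why: Williamson etherification of the only free phenol.

Step 3
Reactants: 4 4-(allyloxy)-2,2-diphenyl-1,3-benzodioxole
Product: 5 5-allyl-2,2-diphenyl-1,3-benzodioxol-4-ol
Conditions: N,N-diethylaniline, 190 °C
Reagents that add atoms: none
Why: Aromatic Claisen rearrangement ([3,3] shift, then tautomerisation) moves the allyl group to the single free ortho carbon, which becomes C4a carrying C4 and C3.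

Step 4
Reactants: 5 5-allyl-2,2-diphenyl-1,3-benzodioxol-4-ol; 6 4-(benzyloxy)benzoyl chloride
Product: 7 5-allyl-2,2-diphenyl-1,3-benzodioxol-4-yl 4-(benzyloxy)benzoate
Conditions: Et3N, DMAP (cat.), CH2Cl2, 0 °C → rt
Reagents that add atoms: none
Why: DMAP-catalysed acylation of the hindered phenol installs the O1–C2 bond and ring B with C2 at the ester oxidation level.

Step 5
Reactants: 7 5-allyl-2,2-diphenyl-1,3-benzodioxol-4-yl 4-(benzyloxy)benzoate
Product: 9 4'-O-benzyl-7,8-O-diphenylmethylene-7,8,4'-trihydroxyflav-2-ene, via acyclic enol ether 8 (not isolated)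
Conditions: Cp2Ti(μ-CH2)(μ-Cl)AlMe2 (Tebbe reagent, 4 equiv), pyridine (cat.), THF, 0 → 25 °C, then reflux at high dilution
Reagents that add atoms: none
Why: The Tebbe reagent releases Cp2Ti=CH2, which first methylenates the aryl ester carbonyl (oxatitanacyclobutane, loss of titanocene oxide) to enol ether 8; a second titanium methylidene then exchanges with the terminal allyl double bond to give a titanium alkylidene that adds across the enol-ether C=C and cycloreverts, so that the former ester carbon (C2) and the internal allyl carbon (C3) become doubly bonded. The closest known reaction type is the Tebbe-mediated tandem carbonyl olefination/olefin metathesis of olefinic esters to cyclic enol ethers, a net carbonyl–olefin metathesis. Ring C (O1, C2, C3, C4, C4a, C8a) is closed as a six-membered ring in the ring-closing-metathesis mode through a titanacyclobutane. No stereocentre is created: C2 and C3 are left trigonal on purpose and are set afterwards (syn addition in step 6, catalyst control plus cis preference in step 8). The selectivity needed is methylenation before metathesis and six-ring closure instead of cross-metathesis, which the higher reactivity of the ester towards Cp2Ti=CH2, the ortho relation of the two arms on ring A and dilution during heating should secure.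

Step 6
Reactants: 9 4'-O-benzyl-7,8-O-diphenylmethylene-7,8,4'-trihydroxyflav-2-ene
Product: 11 rac-(2R,3S)-4'-O-benzyl-7,8-O-diphenylmethylene-7,8,4'-trihydroxyflavan-3-ol (2,3-trans), via 3-borylflavan 10 (not isolated)
Conditions: BH3·THF, THF, 0 °C → rt; then aq NaOH, 30% H2O2, 0 °C
Reagents that add atoms: hydrogen peroxide OO
Why: Hydroboration–oxidation: boron adds to C3 of the enol ether (away from O1 and the aryl group) and hydrogen to C2 on the same face, and oxidation with retention should give the 2,3-trans alcohol as a racemate.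

Step 7
Reactants: 11 rac-(2R,3S)-4'-O-benzyl-7,8-O-diphenylmethylene-7,8,4'-trihydroxyflavan-3-ol
Product: 12 rac-4'-O-benzyl-7,8-O-diphenylmethylene-7,8,4'-trihydroxyflavan-3-one
Conditions: Dess–Martin periodinane, NaHCO3, CH2Cl2, 0 °C → rt
Reagents that add atoms: none
Why: Dess–Martin oxidation of the secondary alcohol gives the ketone, which erases C3 and makes C2 (α-keto, α-oxy, benzylic) configurationally labile.

Step 8
Reactants: 12 rac-4'-O-benzyl-7,8-O-diphenylmethylene-7,8,4'-trihydroxyflavan-3-one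
Product: 13 (2R,3R)-4'-O-benzyl-7,8-O-diphenylmethylene-7,8,4'-trihydroxyflavan-3-ol (2,3-cis; protected epioritin)
Conditions: RuCl[(R,R)-TsDPEN](p-cymene) (2 mol%), HCO2H/Et3N (5:2), CH2Cl2, 30 °C
Reagents that add atoms: none
Why: Noyori-type asymmetric transfer hydrogenation run as a dynamic kinetic resolution: Et3N equilibrates the C2 epimers of 12 through the enol while the chiral ruthenium hydride reduces one of them faster, hydride entering anti to the 2-aryl group, so the catalyst should set C3 as R and the cis preference of the reduction should set C2 as R.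

Step 9
Reactants: 13 (2R,3R)-4'-O-benzyl-7,8-O-diphenylmethylene-7,8,4'-trihydroxyflavan-3-ol
Product: 14 (2R,3R,4S)-4'-O-benzyl-4-(2-ethoxyethoxy)-7,8-O-diphenylmethylene-7,8,4'-trihydroxyflavan-3-ol (4β-ether)
Conditions: DDQ (2 equiv), 2-ethoxyethanol (5 equiv), CH2Cl2, rt
Reagents that add atoms: 2-ethoxyethanol CCOCCO
Why: Oxidative benzylic C–H etherification: DDQ abstracts hydride from C4 (cation stabilised by O1 ortho and O7 para on ring A, the more easily oxidised arene) and the alcohol is expected to add anti to the 3-OH, giving a storable C4 cation precursor.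

Step 10
Reactants: 15 daphnetin (7,8-dihydroxycoumarin)
Product: 16 7,8-(diphenylmethylenedioxy)coumarin
Conditions: Ph2CCl2 (1.2 equiv), neat, 170 °C
Reagents that add atoms: dichlorodiphenylmethane ClC(Cl)(c1ccccc1)c1ccccc1
Why: Ketal formation on the catechol of daphnetin gives the lower unit the same ring A protection as the upper unit.

Step 11
Reactants: 16 7,8-(diphenylmethylenedioxy)coumarin
Product: 18 2-ethoxy-7,8-(diphenylmethylenedioxy)-2H-chromene (racemic acetal), via lactol 17 (not isolated)
Conditions: iBu2AlH, CH2Cl2, −78 °C; then EtOH, PPTS (cat.), rt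
Reagents that add atoms: ethanol CCO
Why: Half-reduction of the lactone to the lactol followed by acid-catalysed acetal exchange through the benzopyrylium ion gives the chromene acetal.

Step 12
Reactants: 18 2-ethoxy-7,8-(diphenylmethylenedioxy)-2H-chromene; 19 4-(benzyloxy)phenylboronic acid
Product: 21 (2R)-4'-O-benzyl-7,8-O-diphenylmethylene-7,8,4'-trihydroxyflav-3-ene, via diethyl boronate 20 (not isolated)
Conditions: 19, EtOH, toluene, azeotropic removal of water; then 18, chiral tartaric acid monoamide catalyst (5 mol%), Yb(OTf)3 (4 mol%), EtOAc, −40 °C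
Reagents that add atoms: none
Why: Enantioselective boronate addition to an oxocarbenium ion: the acid pair ionises the acetal to the achiral benzopyrylium ion and the chiral tartrate-bound aryl boronate delivers ring B to one face of C2, so the catalyst sets C2 of the lower unit.

Step 13
Reactants: 21 (2R)-4'-O-benzyl-7,8-O-diphenylmethylene-7,8,4'-trihydroxyflav-3-ene
Product: 22 (2S,3R,4R)-4'-O-benzyl-7,8-O-diphenylmethylene-7,8,4'-trihydroxyflavan-3,4-diol cyclic 3,4-phenylboronate (protected ent-oritin-4α-ol)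
Conditions: OsO4 (2 mol%), NMO (1.5 equiv), PhB(OH)2 (1.2 equiv), CH2Cl2, rt
Reagents that add atoms: osmium tetroxide O=[Os](=O)(=O)=O (oxygen atoms, resupplied by N-methylmorpholine N-oxide C[N+]1([O-])CCOCC1); phenylboronic acid OB(O)c1ccccc1
Why: Catalytic syn-dihydroxylation of C3=C4 from the face opposite to the 2-aryl group should give the 2,3-trans-3,4-cis diol, which is captured in situ as the cyclic boronate that masks the ionisable benzylic 4-OH for the coupling.

Step 14
Reactants: 14 (2R,3R,4S)-4-(2-ethoxyethoxy) ether of protected epioritin; 22 cyclic phenylboronate of protected ent-oritin-4α-ol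
Product: 24 protected dimer, via dimer boronate 23 (not isolated)
Conditions: 22 (3 equiv), TMSOTf (0.3 equiv), CH2Cl2, −78 → −40 °C; then 30% H2O2, aq NaHCO3, THF, 0 °C
Reagents that add atoms: none
Why: Friedel–Crafts alkylation: TMSOTf ionises the 4-ether to the benzylic C4 cation, which is attacked by C6 of 22 (ortho to O7 and para to O1, whereas C5 is less activated and peri-hindered) anti to the axial 3-OH of the 2,3-cis unit, which should give the 3,4-trans (4β) bond, and the oxidative work-up cleaves the boronate.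

Step 15
Reactants: 24 protected dimer
Product: 25 target
Conditions: H2 (1 atm), Pd(OH)2/C, THF/MeOH, rt
Reagents that add atoms: none
Why: Neutral hydrogenolysis removes the two benzyl ethers and the two diphenylmethylene ketals without touching a stereocentre.

**Compound list**

1 | pyrogallol | Oc1cccc(O)c1O | starting material
2 | 2,2-diphenyl-1,3-benzodioxol-4-ol | Oc1cccc2OC(c3ccccc3)(c3ccccc3)Oc12 | intermediate
3 | allyl bromide | C=CCBr | starting material
4 | 4-(allyloxy)-2,2-diphenyl-1,3-benzodioxole | C=CCOc1cccc2OC(c3ccccc3)(c3ccccc3)Oc12 | intermediate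
5 | 5-allyl-2,2-diphenyl-1,3-benzodioxol-4-ol | C=CCc1ccc2OC(c3ccccc3)(c3ccccc3)Oc2c1O | intermediate
6 | 4-(benzyloxy)benzoyl chloride | O=C(Cl)c1ccc(OCc2ccccc2)cc1 | starting material
7 | 5-allyl-2,2-diphenyl-1,3-benzodioxol-4-yl 4-(benzyloxy)benzoate | C=CCc1ccc2OC(c3ccccc3)(c3ccccc3)Oc2c1OC(=O)c1ccc(OCc2ccccc2)cc1 | intermediate
8 | 5-allyl-4-{[1-(4-benzyloxyphenyl)ethenyl]oxy}-2,2-diphenyl-1,3-benzodioxole (acyclic enol ether, not isolated) | C=CCc1ccc2OC(c3ccccc3)(c3ccccc3)Oc2c1OC(=C)c1ccc(OCc2ccccc2)cc1 | intermediate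
9 | 4'-O-benzyl-7,8-O-diphenylmethylene-7,8,4'-trihydroxyflav-2-ene (2-aryl-4H-chromene) | C(c1ccccc1)Oc1ccc(cc1)C1=CCc2ccc3OC(c4ccccc4)(c4ccccc4)Oc3c2O1 | intermediate
10 | rac-2,3-trans-3-boryl-4'-O-benzyl-7,8-O-diphenylmethyleneflavan (drawn as the monoalkylborane, one enantiomer; not isolated) | C(c1ccccc1)Oc1ccc(cc1)[C@H]1Oc2c(ccc3OC(c4ccccc4)(c4ccccc4)Oc23)C[C@@H]1B | intermediate
11 | rac-(2R,3S)-4'-O-benzyl-7,8-O-diphenylmethylene-7,8,4'-trihydroxyflavan-3-ol (2,3-trans, racemic, one enantiomer drawn) | C(c1ccccc1)Oc1ccc(cc1)[C@H]1Oc2c(ccc3OC(c4ccccc4)(c4ccccc4)Oc23)C[C@@H]1O | intermediate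
12 | rac-4'-O-benzyl-7,8-O-diphenylmethylene-7,8,4'-trihydroxyflavan-3-one (racemic, C2 labile) | C(c1ccccc1)Oc1ccc(cc1)C1Oc2c(ccc3OC(c4ccccc4)(c4ccccc4)Oc23)CC1=O | intermediate
13 | (2R,3R)-4'-O-benzyl-7,8-O-diphenylmethylene-7,8,4'-trihydroxyflavan-3-ol (2,3-cis) | C(c1ccccc1)Oc1ccc(cc1)[C@H]1Oc2c(ccc3OC(c4ccccc4)(c4ccccc4)Oc23)C[C@H]1O | intermediate
14 | (2R,3R,4S)-4'-O-benzyl-4-(2-ethoxyethoxy)-7,8-O-diphenylmethylene-7,8,4'-trihydroxyflavan-3-ol (4β-ether) | C(c1ccccc1)Oc1ccc(cc1)[C@H]1Oc2c(ccc3OC(c4ccccc4)(c4ccccc4)Oc23)[C@H](OCCOCC)[C@H]1O | intermediate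
15 | daphnetin (7,8-dihydroxycoumarin) | O=C1C=Cc2ccc(O)c(O)c2O1 | starting material
16 | 7,8-(diphenylmethylenedioxy)coumarin | O=C1C=Cc2ccc3OC(c4ccccc4)(c4ccccc4)Oc3c2O1 | intermediate
17 | 7,8-(diphenylmethylenedioxy)-2H-chromen-2-ol (lactol, racemic, not isolated) | OC1C=Cc2ccc3OC(c4ccccc4)(c4ccccc4)Oc3c2O1 | intermediate
18 | 2-ethoxy-7,8-(diphenylmethylenedioxy)-2H-chromene (racemic) | CCOC1C=Cc2ccc3OC(c4ccccc4)(c4ccccc4)Oc3c2O1 | intermediate
19 | 4-(benzyloxy)phenylboronic acid | OB(O)c1ccc(OCc2ccccc2)cc1 | starting material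
20 | diethyl [4-(benzyloxy)phenyl]boronate (not isolated) | CCOB(OCC)c1ccc(OCc2ccccc2)cc1 | intermediate
21 | (2R)-4'-O-benzyl-7,8-O-diphenylmethylene-7,8,4'-trihydroxyflav-3-ene (2-aryl-2H-chromene, aryl β) | c1cc2c(c3OC(c4ccccc4)(c4ccccc4)Oc13)O[C@@H](c1ccc(OCc3ccccc3)cc1)C=C2 | intermediate
22 | (2S,3R,4R)-4'-O-benzyl-7,8-O-diphenylmethylene-7,8,4'-trihydroxyflavan-3,4-diol cyclic 3,4-phenylboronate (2,3-trans-3,4-cis) | c1cc2c(c3OC(c4ccccc4)(c4ccccc4)Oc13)O[C@@H](c1ccc(OCc3ccccc3)cc1)[C@@H]1OB(c3ccccc3)O[C@@H]12 | intermediate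
23 | protected dimer, cyclic 3,4-phenylboronate of the lower unit (not isolated) | C(c1ccccc1)Oc1ccc(cc1)[C@H]1Oc2c(ccc3OC(c4ccccc4)(c4ccccc4)Oc23)[C@H](c2cc3c(c4OC(c5ccccc5)(c5ccccc5)Oc24)O[C@@H](c2ccc(OCc4ccccc4)cc2)[C@@H]2OB(c4ccccc4)O[C@@H]23)[C@H]1O | intermediate
24 | protected dimer (upper unit 2α-aryl, 3α-OH, 4β-aryl; lower unit 2β-aryl, 3α-OH, 4α-OH) | C(c1ccccc1)Oc1ccc(cc1)[C@H]1Oc2c(ccc3OC(c4ccccc4)(c4ccccc4)Oc23)[C@H](c2cc3c(c4OC(c5ccccc5)(c5ccccc5)Oc24)O[C@@H](c2ccc(OCc4ccccc4)cc2)[C@H](O)[C@@H]3O)[C@H]1O | intermediate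
25 | (2R,3R,4S)-2-(4-hydroxyphenyl)chroman-3,7,8-triol joined from C4 to C6 of (2S,3R,4R)-2-(4-hydroxyphenyl)chroman-3,4,7,8-tetrol | Oc1ccc([C@H]2Oc3c(ccc(O)c3O)[C@H](c3cc4c(c(O)c3O)O[C@@H](c3ccc(O)cc3)[C@H](O)[C@@H]4O)[C@H]2O)cc1 | target

**Count and risks**

Total steps: 15. Longest linear sequence: 11 (steps 1–9, 14, 15).

Step 5 is the most likely to fail. The titanium alkylidene may not engage the hindered, aryl-conjugated enol ether, so that the cascade stops at the acyclic stage or the enol ether decomposes on heating. The fallback separates the two events and changes the metathesis metal. It sets out from 7: Petasis methylenation (Cp2TiMe2, toluene, 65 °C) gives the acyclic enol ether 8, now isolated by filtration through basic alumina. Ring-closing metathesis with RuCl2(H2IMes)(PCy3)(=CHPh) (second-generation Grubbs catalyst, toluene, 70 °C) then closes ring C and the route is rejoined at 9. This fallback makes no compound outside the list (F0).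

Step 8 is the second risk. Enantioface discrimination may be poor on a ketone that has no aryl group on the carbonyl, and base-induced enolisation and air oxidation of the flavan-3-one may compete with reduction. The fallback moves the absolute control to the hydroboration and uses substrate control for the cis relation. It sets out from 9: hydroboration with monoisopinocampheylborane (antipode chosen for the 2R,3S product) and oxidative work-up should give the single-enantiomer trans alcohol (2R,3S)-4'-O-benzyl-7,8-O-diphenylmethylene-7,8,4'-trihydroxyflavan-3-ol F1. Buffered Dess–Martin oxidation at 0 °C gives the ketone (2R)-4'-O-benzyl-7,8-O-diphenylmethylene-7,8,4'-trihydroxyflavan-3-one F2, which is used at once. LiBH(s-Bu)3 in THF at −78 °C should deliver hydride anti to the 2-aryl group and the route is rejoined at 13.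

Step 14 is the third risk. The C4 cation may be alkylated by ring A of a second molecule of 14 (oligomer formation), and attack by the moderately nucleophilic lower unit may be slow. The fallback blocks C6 of the upper unit with a removable halogen. It sets out from 13: NBS (CH2Cl2, −78 → 0 °C) should brominate the most activated position to give (2R,3R)-6-bromo-4'-O-benzyl-7,8-O-diphenylmethylene-7,8,4'-trihydroxyflavan-3-ol F3. DDQ and 2-ethoxyethanol give the 4β-(2-ethoxyethoxy) ether of the 6-bromo compound F4. Coupling with 22 (TMSOTf, −78 °C) gives the 6-bromo dimer boronate F5, and H2O2 work-up gives the 6-bromo protected dimer diol F6. Hydrogenolysis with H2, Pd(OH)2/C and Et3N removes bromine together with the benzyl and ketal groups, and the route is rejoined at 25.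

**Further compounds**

F0 | step 5 | none | none
F1 | step 8 | (2R,3S)-4'-O-benzyl-7,8-O-diphenylmethylene-7,8,4'-trihydroxyflavan-3-ol (single enantiomer, 2,3-trans) | C(c1ccccc1)Oc1ccc(cc1)[C@H]1Oc2c(ccc3OC(c4ccccc4)(c4ccccc4)Oc23)C[C@@H]1O
F2 | step 8 | (2R)-4'-O-benzyl-7,8-O-diphenylmethylene-7,8,4'-trihydroxyflavan-3-one | C(c1ccccc1)Oc1ccc(cc1)[C@H]1Oc2c(ccc3OC(c4ccccc4)(c4ccccc4)Oc23)CC1=O
F3 | step 14 | (2R,3R)-6-bromo-4'-O-benzyl-7,8-O-diphenylmethylene-7,8,4'-trihydroxyflavan-3-ol | C(c1ccccc1)Oc1ccc(cc1)[C@H]1Oc2c(cc(Br)c3OC(c4ccccc4)(c4ccccc4)Oc23)C[C@H]1O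
F4 | step 14 | (2R,3R,4S)-6-bromo-4'-O-benzyl-4-(2-ethoxyethoxy)-7,8-O-diphenylmethylene-7,8,4'-trihydroxyflavan-3-ol | C(c1ccccc1)Oc1ccc(cc1)[C@H]1Oc2c(cc(Br)c3OC(c4ccccc4)(c4ccccc4)Oc23)[C@H](OCCOCC)[C@H]1O
F5 | step 14 | 6-bromo protected dimer, cyclic 3,4-phenylboronate of the lower unit | C(c1ccccc1)Oc1ccc(cc1)[C@H]1Oc2c(cc(Br)c3OC(c4ccccc4)(c4ccccc4)Oc23)[C@H](c2cc3c(c4OC(c5ccccc5)(c5ccccc5)Oc24)O[C@@H](c2ccc(OCc4ccccc4)cc2)[C@@H]2OB(c4ccccc4)O[C@@H]23)[C@H]1O
F6 | step 14 | 6-bromo protected dimer | C(c1ccccc1)Oc1ccc(cc1)[C@H]1Oc2c(cc(Br)c3OC(c4ccccc4)(c4ccccc4)Oc23)[C@H](c2cc3c(c4OC(c5ccccc5)(c5ccccc5)Oc24)O[C@@H](c2ccc(OCc4ccccc4)cc2)[C@H](O)[C@@H]3O)[C@H]1O
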